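The data are simulated from invented constants, and the scatter is random.

The substrate keeps the same pace in the two runs so far: at 0.417 min the alpha run shows 23.9% of it and the eta run 24.2%, with 2.1 equiv of first nucleophile charged against 3.3 equiv, and target reads highest at that same time in both runs.

the same everywhere: substrate 0.081 M; protic impurity 0.0162 M

|  | first nucleophile | second nucleophile | remark | time |
|---|---|---|---|---|
| alpha | 2.1 equiv | 1.2 equiv | run made earlier |  |
| eta | 3.3 equiv | 1.2 equiv | run made earlier |  |
| flask | 1.50 equiv | 1.20 equiv |  | 6.0 min |

- alpha (time / min: target / %, substrate / %): 0.167: 27.8, 56.6; 0.200: 29.9, 51.7; 0.417: 36.2, 23.9; 0.833: 29.7, 6.9; 2.00: 19.7, 0; 4.00: 17.3, 0; 8.00: 19.8, 0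
- eta (time / min: target / %, substrate / %): 0.167: 30.3, 55.8; 0.200: 35.0, 51.5; 0.417: 40.3, 24.2; 0.833: 33.2, 6.3; 2.00: 22.4, 0.7; 4.00: 21.6, 0; 8.00: 21.2, 0

(scatter of a reading: 1 percentage point)



- time up to 6.0 min at which target stands highest
- the amount of target, in percent of the substrate charged, at that time
- earliest time at which at least nineteen twentieths of that best amount are there, in min
- latest time at which they still are, in min

You asked for a quick number, so we let the first nucleophile change how much target comes and leave when it comes at that shared reading. The steady late readings, from 2.00 min on, give us the split charge, the equivalents of first nucleophile at which target takes as much of the reacting substrate as the competing route, a selectivity factor written in equivalents: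

share of target = [first nucleophile] / ([first nucleophile] + split charge), both in equivalents

late mean: alpha 18.9%, eta 21.7%, ratio 1.15

split charge = 1.15

flask share over alpha share = 0.876

best = 36.2% × 0.876 = 31.7%

The split charge is a loose reading, since it rests on a small ratio between scattered means. Your forecast gives 33% at 0.36 min, with a window from 0.27 min to 0.52 min, and calls the gain “a saturating competition”. We stand lower and later, at 31.7% and 0.417 min.

The flask stands highest at 0.416 min with 31.7%, and holds the asked share of that amount from 0.287 min to 0.595 min.

    first nucleophile + protic impurity → quenched reagent (k = 2.40 /M/s)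
    substrate ⇌ intermediate (K = 0.0580, k = 0.0560 /s)
    target ⇌ isomer of the product (K = 3.00, k = 0.0330 /s)
    second nucleophile + intermediate → other capture product (k = 390 /M/s)
    first nucleophile + intermediate → target (k = 730 /M/s)

In the flask target passes into isomer of the product and back, with a relaxation half-life of 0.263 min by that step alone, short against 6.0 min, and at 6.00 min it holds 16.0% of target beside 48.1% of isomer. The split charge puts the flask's plateau at 16.6%. For the neighbour with 0.380 equiv of first nucleophile it reckons a peak of 13.9%, and that neighbour gives 12.9%.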